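**Plan**
- Target: 5‑(16‑oxoheptadecyl)benzene‑1,3‑diol, chain C1′ (benzylic) to C17′ (methyl), ketone at C16′.
- Enabling feature: the 1,3‑dihydroxy‑5‑alkylbenzene ring is a folded tetraketide. Ring C1 and C3 (the two C–OH) are the former C3 and C5 carbonyls of a 3,5,7‑triketo ester, ring C5 (chain‑bearing) is the former C7 ketone, and ring C6 is the former ester‑activated C2.
- Retrosynthetic cuts, in order: (i) C6–H back to C6–CO2Me and the C16′ ketone back to a dioxolane; (ii) ring bond C5–C6, opening the benzene to the 3,5,7‑triketo ester; (iii) C6–C7 of that ester, giving the trianion of methyl 3,5‑dioxohexanoate plus a C18 Weinreb amide; (iv) chain bond C10′–C11′, giving 11‑bromoundecanoic acid plus a hept‑6‑enyl Grignard reagent.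
- Forward: the C18 chain is joined first, its terminal alkene is turned into the masked methyl ketone, the chain is extended to the tetraketide, the only ring closes in step 7, and ester and ketal are then removed.
- Stereochemistry: the target has no stereocentre and no stereogenic double bond, so nothing has to be set.

Key step: step 7

Remark: because the target is achiral, the requested single stereoisomer is the compound itself. Polycarbonyl compounds are drawn in their all‑keto forms although they will exist as enol mixtures.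

**Route**

Step 1
Reactants: 1 7‑bromohept‑1‑ene; 2 11‑bromoundecanoic acid
Product: 5 octadec‑17‑enoic acid, via hept‑6‑enylmagnesium bromide 3 (not isolated), via chloromagnesium 11‑bromoundecanoate 4 (not isolated)
Conditions: 1, Mg, THF, rt→45 °C; separately 2, MeMgCl (1.0 equiv), THF, −20 °C; then Li2CuCl4 (3 mol %), addition of 3 (1.3 equiv), −20 °C→rt; 1 M HCl work‑up
Reagents that add atoms: none
Why: Copper‑catalysed (Kochi‑type, Li2CuCl4) sp3–sp3 cross‑coupling of a primary alkyl Grignard reagent with a primary alkyl bromide should proceed cleanly because the acidic proton is removed beforehand as the magnesium carboxylate, which does not add Grignard reagents at this temperature.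

Step 2
Reactants: 5 octadec‑17‑enoic acid
Product: 7 N‑methoxy‑N‑methyloctadec‑17‑enamide, via 1‑(imidazol‑1‑yl)octadec‑17‑en‑1‑one 6 (not isolated)
Conditions: CDI (1.2 equiv), CH2Cl2, rt, 1 h; then MeNH(OMe)·HCl (1.5 equiv), rt, 12 h
Reagents that add atoms: N,O‑dimethylhydroxylamine hydrochloride, CNOC.Cl
Why: Acyl‑imidazole activation followed by aminolysis is a standard Weinreb amide synthesis and leaves the terminal alkene untouched.

Step 3
Reactants: 7 N‑methoxy‑N‑methyloctadec‑17‑enamide
Product: 8 N‑methoxy‑N‑methyl‑17‑oxooctadecanamide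
Conditions: PdCl2 (10 mol %), Cu(OAc)2 (20 mol %), O2 (1 atm), DMA/H2O 7:1, rt→40 °C
Reagents that add atoms: water, O (source of the ketone oxygen; dioxygen, O=O, is the terminal oxidant)
Why: Tsuji–Wacker oxidation should give the methyl ketone by Markovnikov hydroxypalladation of the unhindered terminal alkene and β‑hydride elimination, with the tertiary amide as a spectator.

Step 4
Reactants: 8 N‑methoxy‑N‑methyl‑17‑oxooctadecanamide
Product: 9 N‑methoxy‑N‑methyl‑16‑(2‑methyl‑1,3‑dioxolan‑2‑yl)hexadecanamide
Conditions: HOCH2CH2OH (5 equiv), TsOH·H2O (2 mol %), toluene, reflux, Dean–Stark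
Reagents that add atoms: ethylene glycol, OCCO
Why: Acid‑catalysed ketalisation with azeotropic removal of water masks the methyl ketone as a base‑stable dioxolane, and the Weinreb amide, unlike an ester, cannot transesterify with the diol.

Step 5
Reactants: 10 dehydroacetic acid (3‑acetyl‑4‑hydroxy‑6‑methyl‑2H‑pyran‑2‑one)
Product: 12 methyl 3,5‑dioxohexanoate, via methyl 2‑acetyl‑3,5‑dioxohexanoate 11 (not isolated)
Conditions: Mg(OMe)2 (2 equiv, from Mg in MeOH), MeOH, reflux; then cold 2 M HCl
Reagents that add atoms: magnesium methoxide, C[O-].C[O-].[Mg+2] (methoxy group; methanol, CO, is the solvent)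
Why: Methoxide opens the pyranone lactone and a retro‑Claisen cleavage then expels the 3‑acetyl group as methyl acetate, the magnesium chelate of the β,δ‑diketo ester protecting it from further cleavage (known degradation of dehydroacetic acid).

Step 6
Reactants: 12 methyl 3,5‑dioxohexanoate; 9 N‑methoxy‑N‑methyl‑16‑(2‑methyl‑1,3‑dioxolan‑2‑yl)hexadecanamide
Product: 14 methyl 22‑(2‑methyl‑1,3‑dioxolan‑2‑yl)‑3,5,7‑trioxodocosanoate, via trilithiated methyl 3,5‑dioxohexanoate 13 (not isolated)
Conditions: 12 (1.5 equiv), LDA (4.5 equiv), THF, −78→0 °C, 1 h; then 9 (1.0 equiv), THF, −78→0 °C; AcOH/THF quench at −78 °C, pH 5 phosphate buffer; crude 14 freed from excess 12 under high vacuum and used at once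
Reagents that add atoms: none
Why: In this polyanion γ‑acylation the last‑formed terminal carbanion C6 of the trianion is the most nucleophilic site and should add to the Weinreb amide, whose chelated tetrahedral adduct prevents over‑addition and keeps the acidic product from quenching unreacted trianion.

Step 7
Reactants: 14 methyl 22‑(2‑methyl‑1,3‑dioxolan‑2‑yl)‑3,5,7‑trioxodocosanoate
Product: 16 methyl 2,4‑dihydroxy‑6‑[15‑(2‑methyl‑1,3‑dioxolan‑2‑yl)pentadecyl]benzoate, via methyl 2‑hydroxy‑2‑[15‑(2‑methyl‑1,3‑dioxolan‑2‑yl)pentadecyl]‑4,6‑dioxocyclohexane‑1‑carboxylate 15 (not isolated)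
Conditions: K2CO3 (2.5 equiv), degassed MeOH, 0 °C→rt, N2, 12 h; AcOH to pH 6
Reagents that add atoms: none
Why: Carbonate forms the C2 enolate (flanked by the ester and the C3 ketone), which adds to the C7 ketone to give cyclic aldol 15; E1cB loss of water and enolisation of the C3 and C5 carbonyls then deliver the benzene ring as an irreversible thermodynamic sink. The closest known reaction type is the biomimetic aldol cyclisation–aromatisation of 3,5,7‑triketo esters to 6‑substituted β‑resorcylates under mild base. The ring closes in the 6‑(enolexo)‑exo‑trig mode by forming the bond between ester‑bearing C2 and chain‑bearing C7. The two stereocentres of 15 are uncontrolled and irrelevant, since both are erased on aromatisation and 16 is achiral. The step needs C2→C7 aldol closure to outrun C6→C1 Claisen closure (acylphloroglucinol) and O‑acylation to the 4‑hydroxy‑2‑pyranone; a non‑chelating potassium base in methanol, the higher electrophilicity of the ketone over the ester and the double activation of C2 should secure this. The dioxolane keeps the remote ketone out of all enolate chemistry, and methanol as solvent makes ester exchange degenerate.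

Step 8
Reactants: 16 methyl 2,4‑dihydroxy‑6‑[15‑(2‑methyl‑1,3‑dioxolan‑2‑yl)pentadecyl]benzoate
Product: 19 Hansfordiol B, 5‑(16‑oxoheptadecyl)benzene‑1,3‑diol, via 2,4‑dihydroxy‑6‑[15‑(2‑methyl‑1,3‑dioxolan‑2‑yl)pentadecyl]benzoic acid 17 (not isolated), via 2,4‑dihydroxy‑6‑(16‑oxoheptadecyl)benzoic acid 18 (not isolated)
Conditions: KOH (10 equiv), degassed MeOH/H2O, reflux, N2; MeOH removed, then dioxane, 3 M HCl to pH 1, 80 °C, N2
Reagents that add atoms: water, O
Why: Hydroxide saponifies the hindered salicylate‑type ester while the ketal is inert to base, and acidification then hydrolyses the dioxolane and lets β‑resorcylic acid 18 lose CO2 by ipso‑protonation of the electron‑rich ring (protodecarboxylation typical of 2,4‑dihydroxybenzoic acids).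

**Compound list**
1 | 7‑bromohept‑1‑ene | C=CCCCCCBr | starting material
2 | 11‑bromoundecanoic acid | OC(=O)CCCCCCCCCCBr | starting material
3 | hept‑6‑enylmagnesium bromide | C=CCCCCC[Mg]Br | intermediate (not isolated)
4 | chloromagnesium 11‑bromoundecanoate | [O-]C(=O)CCCCCCCCCCBr.[Mg+2].[Cl-] | intermediate (not isolated)
5 | octadec‑17‑enoic acid | C=CCCCCCCCCCCCCCCCC(=O)O | intermediate
6 | 1‑(imidazol‑1‑yl)octadec‑17‑en‑1‑one | C=CCCCCCCCCCCCCCCCC(=O)n1ccnc1 | intermediate (not isolated)
7 | N‑methoxy‑N‑methyloctadec‑17‑enamide | C=CCCCCCCCCCCCCCCCC(=O)N(C)OC | intermediate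
8 | N‑methoxy‑N‑methyl‑17‑oxooctadecanamide | CC(=O)CCCCCCCCCCCCCCCC(=O)N(C)OC | intermediate
9 | N‑methoxy‑N‑methyl‑16‑(2‑methyl‑1,3‑dioxolan‑2‑yl)hexadecanamide | CC1(OCCO1)CCCCCCCCCCCCCCCC(=O)N(C)OC | intermediate
10 | dehydroacetic acid | CC(=O)C1=C(O)C=C(C)OC1=O | starting material
11 | methyl 2‑acetyl‑3,5‑dioxohexanoate (as its magnesium chelate) | COC(=O)C(C(C)=O)C(=O)CC(C)=O | intermediate (not isolated)
12 | methyl 3,5‑dioxohexanoate | COC(=O)CC(=O)CC(C)=O | intermediate
13 | trilithiated methyl 3,5‑dioxohexanoate | [Li+].[Li+].[Li+].COC(=O)[CH-]C(=O)[CH-]C(=O)[CH2-] | intermediate (not isolated)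
14 | methyl 22‑(2‑methyl‑1,3‑dioxolan‑2‑yl)‑3,5,7‑trioxodocosanoate | COC(=O)CC(=O)CC(=O)CC(=O)CCCCCCCCCCCCCCCC1(C)OCCO1 | intermediate (key‑step precursor)
15 | methyl 2‑hydroxy‑2‑[15‑(2‑methyl‑1,3‑dioxolan‑2‑yl)pentadecyl]‑4,6‑dioxocyclohexane‑1‑carboxylate (transient diastereomer mixture, both centres lost on aromatisation) | COC(=O)C1C(=O)CC(=O)CC1(O)CCCCCCCCCCCCCCCC2(C)OCCO2 | intermediate (not isolated)
16 | methyl 2,4‑dihydroxy‑6‑[15‑(2‑methyl‑1,3‑dioxolan‑2‑yl)pentadecyl]benzoate | COC(=O)c1c(O)cc(O)cc1CCCCCCCCCCCCCCCC2(C)OCCO2 | intermediate (key‑step product)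
17 | 2,4‑dihydroxy‑6‑[15‑(2‑methyl‑1,3‑dioxolan‑2‑yl)pentadecyl]benzoic acid (in the flask as its potassium salt) | OC(=O)c1c(O)cc(O)cc1CCCCCCCCCCCCCCCC2(C)OCCO2 | intermediate (not isolated)
18 | 2,4‑dihydroxy‑6‑(16‑oxoheptadecyl)benzoic acid | CC(=O)CCCCCCCCCCCCCCCc1cc(O)cc(O)c1C(=O)O | intermediate (not isolated)
19 | Hansfordiol B, 5‑(16‑oxoheptadecyl)benzene‑1,3‑diol | CC(=O)CCCCCCCCCCCCCCCc1cc(O)cc(O)c1 | target

**Step count**
Total: 8 steps. Longest linear sequence: 7 steps (1 → 2 → 3 → 4 → 6 → 7 → 8); step 5 is a one‑step side branch.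

**Steps most likely to fail, with fallbacks**

Step 6. The strongly basic trianion may enolise the Weinreb amide instead of adding to it, and the triketo ester may cyclise in an uncontrolled way during quench and handling. The fallback sets out from 9 and replaces the open‑chain trianion by a masked one. Commercial 2,2,6‑trimethyl‑4H‑1,3‑dioxin‑4‑one would be deprotonated with LiHMDS and C‑acetylated with acetyl chloride to give 2,2‑dimethyl‑6‑(2‑oxopropyl)‑4H‑1,3‑dioxin‑4‑one F1. Its dianion (LDA, 2 equiv, THF, −78 °C) would be acylated at the terminal methyl by 9 to give 6‑[19‑(2‑methyl‑1,3‑dioxolan‑2‑yl)‑2,4‑dioxononadecyl]‑2,2‑dimethyl‑4H‑1,3‑dioxin‑4‑one F2, which is far more stable than the open triketo ester. Heating F2 in toluene at 110 °C with methanol should expel acetone by retro‑[4+2] and trap the acylketene as the methyl ester, returning to the route at 14 immediately before the cyclisation.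

Step 7. Claisen closure, pyranone lactonisation or a stalled aldol adduct that does not dehydrate may divert the cyclisation. The fallback sets out from 9 and builds the same ring by a Michael–Claisen annulation followed by dehydrogenation. DIBAL‑H reduction (THF, −78 °C) should give 16‑(2‑methyl‑1,3‑dioxolan‑2‑yl)hexadecanal F3. Wittig olefination with 1‑(triphenylphosphoranylidene)propan‑2‑one should give (E)‑19‑(2‑methyl‑1,3‑dioxolan‑2‑yl)nonadec‑3‑en‑2‑one F4. Dimethyl malonate with NaOMe in refluxing methanol (conjugate addition, then intramolecular Claisen condensation) should give methyl 2‑hydroxy‑6‑[15‑(2‑methyl‑1,3‑dioxolan‑2‑yl)pentadecyl]‑4‑oxocyclohex‑2‑ene‑1‑carboxylate F5. Bromination–dehydrobromination (Br2, DMF, 0 °C then gentle warming, quenched into aqueous NaHCO3 to spare the ketal) should aromatise F5 and return to the route at 16.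

Step 1. Homocoupling and reduction of the alkyl halides, or poor solubility of the magnesium carboxylate at low temperature, may erode the cross‑coupling. The fallback sets out from 2 and forms the chain by olefination, which also makes the Wacker oxidation unnecessary. Heating 2 with PPh3 in acetonitrile should give (10‑carboxydecyl)triphenylphosphonium bromide F6. Its ylide (NaHMDS, 2 equiv, THF, −78 °C) would react selectively at the aldehyde of 6‑oxoheptanal F7, freshly made by ozonolysis of 1‑methylcyclohexene with Me2S work‑up, to give (Z)‑17‑oxooctadec‑11‑enoic acid F8. Hydrogenation (H2, Pd/C, EtOAc) should give 17‑oxooctadecanoic acid F9, and CDI/MeNH(OMe)·HCl amidation as in step 2 returns to the route at 8.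

**Further compounds**
F1 | step 6 | 2,2‑dimethyl‑6‑(2‑oxopropyl)‑4H‑1,3‑dioxin‑4‑one | CC(=O)CC1=CC(=O)OC(C)(C)O1
F2 | step 6 | 6‑[19‑(2‑methyl‑1,3‑dioxolan‑2‑yl)‑2,4‑dioxononadecyl]‑2,2‑dimethyl‑4H‑1,3‑dioxin‑4‑one | CC1(C)OC(=O)C=C(CC(=O)CC(=O)CCCCCCCCCCCCCCCC2(C)OCCO2)O1
F3 | step 7 | 16‑(2‑methyl‑1,3‑dioxolan‑2‑yl)hexadecanal | CC1(OCCO1)CCCCCCCCCCCCCCCC=O
F4 | step 7 | (E)‑19‑(2‑methyl‑1,3‑dioxolan‑2‑yl)nonadec‑3‑en‑2‑one | CC(=O)/C=C/CCCCCCCCCCCCCCCC1(C)OCCO1
F5 | step 7 | methyl 2‑hydroxy‑6‑[15‑(2‑methyl‑1,3‑dioxolan‑2‑yl)pentadecyl]‑4‑oxocyclohex‑2‑ene‑1‑carboxylate (racemic, centres lost on aromatisation) | COC(=O)C1C(O)=CC(=O)CC1CCCCCCCCCCCCCCCC2(C)OCCO2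
F6 | step 1 | (10‑carboxydecyl)triphenylphosphonium bromide | OC(=O)CCCCCCCCCC[P+](c1ccccc1)(c1ccccc1)c1ccccc1.[Br-]
F7 | step 1 | 6‑oxoheptanal | CC(=O)CCCCC=O
F8 | step 1 | (Z)‑17‑oxooctadec‑11‑enoic acid | CC(=O)CCCC/C=C\CCCCCCCCCC(=O)O
F9 | step 1 | 17‑oxooctadecanoic acid | CC(=O)CCCCCCCCCCCCCCCC(=O)O
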